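**Plan**

Numbering: quinone ring C1(=O), C2(CH3), C3, C4(=O), C5, C6(side chain); side chain C1'–C16' counted from the ring; the target is (2'E,6'E,10'E,12'R).
Cuts: (a) quinone to hydroquinone dimethyl ether and diol to bis-TBS ether; (b) C1'–C2' and C3'–CH3 together, possible because C2'=C3' is an E-trisubstituted alkene carrying a methyl on C3' and separated from ring carbon C6 only by the CH2 C1', so it maps onto a terminal alkyne, Me3Al and a benzylic chloride; (c) C9'–C10' (sp3–sp2 Suzuki coupling); (d) C11'–C12' (iodo-aldol).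
Forward: the C10'–C16' vinyl iodide (steps 1–4) and the C2'–C9' silyl dienyne (steps 5–7) are joined at C9'–C10' (step 8), the alkyne is freed (step 9), the arene (steps 10–13) is attached together with the C3' methyl in one pot (step 14), then desilylation and oxidation to the quinone (steps 15–16). No ring is formed; the only ring is bought as a phenol.
Stereochemistry: C12' (R) from the catalyst-controlled iodo-aldol; 10'E from its Z-selectivity plus retention in the Suzuki coupling; 6'E from a stabilised Wittig olefination; 2'E from syn methylalumination plus retention in the nickel coupling.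

Key step: step 14

Assumption: in step 2 the (S)-configured oxazaborolidinium catalyst is taken to direct the allenolate to the si face of the bound aldehyde, which corresponds to the (R)-carbinol. The configuration of 6 would be confirmed through its MTPA esters, and the mirror-image catalyst would be used with no other change should the sense prove opposite.

**Route**

Step 1
Reactants: 1 4-methylpent-3-en-1-ol
Product: 2 4-methylpent-3-enal
Conditions: Dess–Martin periodinane (1.2 equiv), NaHCO3, CH2Cl2, 0 °C to rt; used at once as a dried CH2Cl2 solution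
Reagents that add atoms: none
Why: Dess–Martin oxidation under buffered, near-neutral conditions should stop at the aldehyde and leave the β,γ-double bond out of conjugation.

Step 2
Reactants: 2 4-methylpent-3-enal; 3 ethyl propiolate
Product: 6 ethyl (2Z)-2-[(1R)-1-hydroxy-4-methylpent-3-en-1-yl]-3-iodoprop-2-enoate, via silyl iodoallenolate 4 (not isolated), via O-TMS aldol adduct 5 (not isolated)
Conditions: TMSI (1.2 equiv), (S)-oxazaborolidinium triflimide [from (S)-α,α-diphenylprolinol, o-tolylboroxine, Tf2NH] (20 mol%), CH2Cl2, −78 °C; then 1 M HCl, THF, 0 °C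
Reagents that add atoms: iodotrimethylsilane, C[Si](C)(C)I
Why: Catalytic asymmetric three-component iodo-aldol (β-iodo Morita–Baylis–Hillman) reaction, in which iodide adds to the ynoate to give the silyl β-iodoallenolate and this adds in a Mukaiyama-type aldol to the aldehyde held on the chiral boron cation, the kinetic pathway giving the Z-iodoalkene and the catalyst's facial bias setting C12' as R.

Step 3
Reactants: 6 ethyl (2Z)-2-[(1R)-1-hydroxy-4-methylpent-3-en-1-yl]-3-iodoprop-2-enoate
Product: 7 (2E,3R)-2-(iodomethylidene)-6-methylhept-5-ene-1,3-diol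
Conditions: DIBAL-H (3.5 equiv), CH2Cl2, −78 to −20 °C; aq. Rochelle salt
Reagents that add atoms: none
Why: 1,2-Reduction of the α,β-unsaturated ester by DIBAL-H at low temperature should give the allylic alcohol without touching the vinyl iodide or its geometry (the descriptor changes from Z to E only through the CIP priorities).

Step 4
Reactants: 7 (2E,3R)-2-(iodomethylidene)-6-methylhept-5-ene-1,3-diol
Product: 8 (2E,3R)-1,3-bis(tert-butyldimethylsilyloxy)-2-(iodomethylidene)-6-methylhept-5-ene
Conditions: TBSOTf (2.5 equiv), 2,6-lutidine (4 equiv), CH2Cl2, −78 to 0 °C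
Reagents that add atoms: tert-butyldimethylsilyl trifluoromethanesulfonate, CC(C)(C)[Si](C)(C)OS(=O)(=O)C(F)(F)F
Why: Silyl triflate with a hindered pyridine base silylates both the primary and the hindered secondary allylic hydroxyl without affecting the vinyl iodide or the C12' centre.

Step 5
Reactants: 9 5-(trimethylsilyl)pent-4-yn-1-ol
Product: 10 5-(trimethylsilyl)pent-4-ynal
Conditions: Dess–Martin periodinane (1.2 equiv), NaHCO3, CH2Cl2, 0 °C to rt
Reagents that add atoms: none
Why: Dess–Martin oxidation of a primary alcohol to the aldehyde, to which the silyl alkyne is inert.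

Step 6
Reactants: 10 5-(trimethylsilyl)pent-4-ynal; 11 2-(triphenylphosphoranylidene)propanal
Product: 12 (2E)-2-methyl-7-(trimethylsilyl)hept-2-en-6-ynal
Conditions: toluene, 90 °C
Reagents that add atoms: none
Why: Wittig olefination with the stabilised formyl ylide should give the (E)-2-methyl enal (this fixes 6'E), and the α-branched enal formed reacts only slowly with more ylide.

Step 7
Reactants: 12 (2E)-2-methyl-7-(trimethylsilyl)hept-2-en-6-ynal
Product: 13 trimethyl[(5E)-6-methylocta-5,7-dien-1-yn-1-yl]silane
Conditions: Ph3PCH3Br, n-BuLi, THF, 0 °C; then 12, 0 °C to rt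
Reagents that add atoms: methyltriphenylphosphonium bromide, C[P+](c1ccccc1)(c1ccccc1)c1ccccc1.[Br-]
Why: Wittig methylenation of the enal gives the terminal 1,3-diene without disturbing the existing E alkene or the silyl alkyne.

Step 8
Reactants: 13 trimethyl[(5E)-6-methylocta-5,7-dien-1-yn-1-yl]silane; 8 (2E,3R)-1,3-bis(tert-butyldimethylsilyloxy)-2-(iodomethylidene)-6-methylhept-5-ene
Product: 15 (5E,9E,11R)-11-(tert-butyldimethylsilyloxy)-10-[(tert-butyldimethylsilyloxy)methyl]-6,14-dimethyl-1-(trimethylsilyl)pentadeca-5,9,13-trien-1-yne, via alkyl-9-BBN adduct 14 (not isolated)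
Conditions: 13 (1.3 equiv), 9-BBN (0.5 M in THF), 0 °C to rt; then 8, PdCl2(dppf) (5 mol%), AsPh3 (10 mol%), Cs2CO3, H2O, DMF/THF, rt
Reagents that add atoms: none
Why: 9-BBN should hydroborate only the monosubstituted terminus of the 1,3-diene, and the primary alkylborane should undergo B-alkyl Suzuki–Miyaura coupling with the vinyl iodide with retention, which fixes 10'E; any alkyne desilylated by the aqueous base converges in step 9.

Step 9
Reactants: 15 (5E,9E,11R)-11-(tert-butyldimethylsilyloxy)-10-[(tert-butyldimethylsilyloxy)methyl]-6,14-dimethyl-1-(trimethylsilyl)pentadeca-5,9,13-trien-1-yne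
Product: 16 (5E,9E,11R)-11-(tert-butyldimethylsilyloxy)-10-[(tert-butyldimethylsilyloxy)methyl]-6,14-dimethylpentadeca-5,9,13-trien-1-yne
Conditions: K2CO3 (0.5 equiv), MeOH/THF, rt
Reagents that add atoms: none
Why: Carbonate-mediated methanolysis cleaves only the alkynyl C–Si bond, the TBS ethers being stable to K2CO3/MeOH.

Step 10
Reactants: 17 4-methoxy-2-methylphenol
Product: 18 2-hydroxy-5-methoxy-3-methylbenzaldehyde
Conditions: MgCl2 (1.5 equiv), Et3N (3.75 equiv), paraformaldehyde (6.75 equiv), MeCN, reflux; aq. HCl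
Reagents that add atoms: paraformaldehyde (as formaldehyde), C=O
Why: Magnesium-phenoxide-directed ortho-formylation (Casnati–Skattebøl) can only occur at the one free ortho position, the other carrying the methyl group.

Step 11
Reactants: 18 2-hydroxy-5-methoxy-3-methylbenzaldehyde
Product: 19 2,5-dimethoxy-3-methylbenzaldehyde
Conditions: MeI, K2CO3, DMF, rt
Reagents that add atoms: iodomethane, CI
Why: Williamson O-methylation of the phenoxide, with no competing reaction at the aldehyde.

Step 12
Reactants: 19 2,5-dimethoxy-3-methylbenzaldehyde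
Product: 20 (2,5-dimethoxy-3-methylphenyl)methanol
Conditions: NaBH4, MeOH, 0 °C
Reagents that add atoms: none
Why: Borohydride reduction of an aryl aldehyde to the benzylic alcohol.

Step 13
Reactants: 20 (2,5-dimethoxy-3-methylphenyl)methanol
Product: 21 1-(chloromethyl)-2,5-dimethoxy-3-methylbenzene
Conditions: SOCl2 (1.2 equiv), CH2Cl2, 0 °C to rt; used promptly
Reagents that add atoms: thionyl chloride, O=S(Cl)Cl
Why: Chlorodehydroxylation of the electron-rich benzylic alcohol through its chlorosulfite.

Step 14
Reactants: 16 (5E,9E,11R)-11-(tert-butyldimethylsilyloxy)-10-[(tert-butyldimethylsilyloxy)methyl]-6,14-dimethylpentadeca-5,9,13-trien-1-yne; 22 trimethylaluminium; 21 1-(chloromethyl)-2,5-dimethoxy-3-methylbenzene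
Product: 24 (2E,6E,10E,12R)-12-(tert-butyldimethylsilyloxy)-11-[(tert-butyldimethylsilyloxy)methyl]-1-(2,5-dimethoxy-3-methylphenyl)-3,7,15-trimethylhexadeca-2,6,10,14-tetraene, via alkenyldimethylalane 23 (not isolated)
Conditions: 22 (2.5 equiv), Cp2ZrCl2 (0.25 equiv), ClCH2CH2Cl, 0 °C to rt; volatiles removed in vacuo; then 21 (0.9 equiv), Ni(0) [NiCl2(PPh3)2 (5 mol%) + n-BuLi (10 mol%)], THF, 0 °C to rt
Reagents that add atoms: none
Why: A methylzirconocene/aluminium species adds CH3 and metal syn across the terminal alkyne, with methyl on the internal carbon C3' and aluminium on C2', to give the (E)-alkenylalane 23 (zirconium-catalysed Negishi methylalumination). Ni(0) then inserts into the benzylic C–Cl bond of 21, the alkenyl group passes from aluminium to nickel, and reductive elimination forms C1'–C2' with retention of alkene geometry; the closest known reaction type is the nickel-catalysed coupling of alkenylalanes with benzylic chlorides used for polyprenylated quinones. No ring is closed and no stereocentre is created; the two new skeletal bonds are C3'–CH3 and C1'–C2'. The step needs regioselective syn addition, which is inherent to a terminal alkyne, and chemoselectivity for the alkyne over the three trisubstituted alkenes, which do not undergo methylalumination under these conditions. Because the arene partner is an electrophile at a benzylic rather than an allylic carbon, there is no SN2' pathway and no E/Z leakage at C2'=C3'. The two TBS ethers keep the hydroxyls from consuming the alane and are poor donors towards the Lewis-acidic metals.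

Step 15
Reactants: 24 (2E,6E,10E,12R)-12-(tert-butyldimethylsilyloxy)-11-[(tert-butyldimethylsilyloxy)methyl]-1-(2,5-dimethoxy-3-methylphenyl)-3,7,15-trimethylhexadeca-2,6,10,14-tetraene
Product: 25 (2E,6E,10E,12R)-1-(2,5-dimethoxy-3-methylphenyl)-11-(hydroxymethyl)-3,7,15-trimethylhexadeca-2,6,10,14-tetraen-12-ol
Conditions: TBAF (3 equiv), THF, 0 °C to rt
Reagents that add atoms: none
Why: Fluoride cleaves both Si–O bonds while the aryl methyl ethers and alkenes are inert, and doing this before the oxidation keeps the base-sensitive quinone away from fluoride.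

Step 16
Reactants: 25 (2E,6E,10E,12R)-1-(2,5-dimethoxy-3-methylphenyl)-11-(hydroxymethyl)-3,7,15-trimethylhexadeca-2,6,10,14-tetraen-12-ol
Product: 26 2-[(2E,6E,10E,12R)-12-hydroxy-11-(hydroxymethyl)-3,7,15-trimethylhexadeca-2,6,10,14-tetraen-1-yl]-6-methylcyclohexa-2,5-diene-1,4-dione
Conditions: CAN (2.5 equiv), MeCN/H2O, 0 °C, short reaction time
Reagents that add atoms: water, O
Why: Ceric ammonium nitrate oxidative demethylation of the p-dimethoxyarene proceeds through the arene radical cation with water adding at the two ipso carbons and methanol leaving, and is fast enough at 0 °C that the alkenes and allylic alcohols should survive.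

**Compound list**

1 | 4-methylpent-3-en-1-ol | CC(C)=CCCO | starting material
2 | 4-methylpent-3-enal | CC(C)=CCC=O | intermediate
3 | ethyl propiolate | C#CC(=O)OCC | starting material
4 | [(1-ethoxy-3-iodopropa-1,2-dien-1-yl)oxy]trimethylsilane (silyl iodoallenolate) | CCOC(O[Si](C)(C)C)=C=CI | intermediate
5 | ethyl (2Z)-3-iodo-2-[(1R)-4-methyl-1-(trimethylsilyloxy)pent-3-en-1-yl]prop-2-enoate | CCOC(=O)/C(=C\I)[C@H](O[Si](C)(C)C)CC=C(C)C | intermediate
6 | ethyl (2Z)-2-[(1R)-1-hydroxy-4-methylpent-3-en-1-yl]-3-iodoprop-2-enoate | CCOC(=O)/C(=C\I)[C@H](O)CC=C(C)C | intermediate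
7 | (2E,3R)-2-(iodomethylidene)-6-methylhept-5-ene-1,3-diol | OC/C(=C\I)[C@H](O)CC=C(C)C | intermediate
8 | (2E,3R)-1,3-bis(tert-butyldimethylsilyloxy)-2-(iodomethylidene)-6-methylhept-5-ene | CC(C)(C)[Si](C)(C)OC/C(=C\I)[C@H](O[Si](C)(C)C(C)(C)C)CC=C(C)C | intermediate
9 | 5-(trimethylsilyl)pent-4-yn-1-ol | C[Si](C)(C)C#CCCCO | starting material
10 | 5-(trimethylsilyl)pent-4-ynal | C[Si](C)(C)C#CCCC=O | intermediate
11 | 2-(triphenylphosphoranylidene)propanal | CC(C=O)=P(c1ccccc1)(c1ccccc1)c1ccccc1 | starting material
12 | (2E)-2-methyl-7-(trimethylsilyl)hept-2-en-6-ynal | C[Si](C)(C)C#CCC/C=C(\C)C=O | intermediate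
13 | trimethyl[(5E)-6-methylocta-5,7-dien-1-yn-1-yl]silane | C[Si](C)(C)C#CCC/C=C(\C)C=C | intermediate
14 | 9-[(3E)-3-methyl-8-(trimethylsilyl)oct-3-en-7-yn-1-yl]-9-borabicyclo[3.3.1]nonane | C[Si](C)(C)C#CCC/C=C(\C)CCB1C2CCCC1CCC2 | intermediate
15 | (5E,9E,11R)-11-(tert-butyldimethylsilyloxy)-10-[(tert-butyldimethylsilyloxy)methyl]-6,14-dimethyl-1-(trimethylsilyl)pentadeca-5,9,13-trien-1-yne | CC(C)=CC[C@@H](O[Si](C)(C)C(C)(C)C)/C(=C/CC/C(C)=C/CCC#C[Si](C)(C)C)CO[Si](C)(C)C(C)(C)C | intermediate
16 | (5E,9E,11R)-11-(tert-butyldimethylsilyloxy)-10-[(tert-butyldimethylsilyloxy)methyl]-6,14-dimethylpentadeca-5,9,13-trien-1-yne | CC(C)=CC[C@@H](O[Si](C)(C)C(C)(C)C)/C(=C/CC/C(C)=C/CCC#C)CO[Si](C)(C)C(C)(C)C | intermediate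
17 | 4-methoxy-2-methylphenol | COc1ccc(O)c(C)c1 | starting material
18 | 2-hydroxy-5-methoxy-3-methylbenzaldehyde | COc1cc(C)c(O)c(C=O)c1 | intermediate
19 | 2,5-dimethoxy-3-methylbenzaldehyde | COc1cc(C)c(OC)c(C=O)c1 | intermediate
20 | (2,5-dimethoxy-3-methylphenyl)methanol | COc1cc(C)c(OC)c(CO)c1 | intermediate
21 | 1-(chloromethyl)-2,5-dimethoxy-3-methylbenzene | COc1cc(C)c(OC)c(CCl)c1 | intermediate
22 | trimethylaluminium | C[Al](C)C | starting material
23 | [(1E,5E,9E,11R)-11-(tert-butyldimethylsilyloxy)-10-[(tert-butyldimethylsilyloxy)methyl]-2,6,14-trimethylpentadeca-1,5,9,13-tetraen-1-yl]dimethylalumane | CC(C)=CC[C@@H](O[Si](C)(C)C(C)(C)C)/C(=C/CC/C(C)=C/CC/C(C)=C/[Al](C)C)CO[Si](C)(C)C(C)(C)C | intermediate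
24 | (2E,6E,10E,12R)-12-(tert-butyldimethylsilyloxy)-11-[(tert-butyldimethylsilyloxy)methyl]-1-(2,5-dimethoxy-3-methylphenyl)-3,7,15-trimethylhexadeca-2,6,10,14-tetraene | CC(C)=CC[C@@H](O[Si](C)(C)C(C)(C)C)/C(=C/CC/C(C)=C/CC/C(C)=C/Cc1cc(OC)cc(C)c1OC)CO[Si](C)(C)C(C)(C)C | intermediate
25 | (2E,6E,10E,12R)-1-(2,5-dimethoxy-3-methylphenyl)-11-(hydroxymethyl)-3,7,15-trimethylhexadeca-2,6,10,14-tetraen-12-ol | CC(C)=CC[C@@H](O)/C(=C/CC/C(C)=C/CC/C(C)=C/Cc1cc(OC)cc(C)c1OC)CO | intermediate
26 | 2-[(2E,6E,10E,12R)-12-hydroxy-11-(hydroxymethyl)-3,7,15-trimethylhexadeca-2,6,10,14-tetraen-1-yl]-6-methylcyclohexa-2,5-diene-1,4-dione | CC(C)=CC[C@@H](O)/C(=C/CC/C(C)=C/CC/C(C)=C/CC1=CC(=O)C=C(C)C1=O)CO | target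

**Totals**

Total step count: 16.
Longest linear sequence: 9 steps (steps 1, 2, 3, 4, 8, 9, 14, 15, 16, from 4-methylpent-3-en-1-ol).

**Steps most likely to fail**

1. Step 2. The β,γ-unsaturated aldehyde may slip into conjugation or self-condense under the silyl iodide and boron Lewis acid before the C–C bond forms, and facial discrimination in the aldol addition may be insufficient. The fallback replaces catalyst control by resolution. It sets out from 2 and 3: magnesium iodide (MgI2·OEt2, CH2Cl2, 0 °C), a milder promoter, should give racemic ethyl (2Z)-2-(1-hydroxy-4-methylpent-3-en-1-yl)-3-iodoprop-2-enoate F1. Lipase-mediated acylation (Pseudomonas cepacia lipase, vinyl acetate, MTBE, rt) is expected, by the empirical rule for secondary alcohols with a branched large arm and an unbranched small arm, to acylate the (R)-enantiomer. This would give ethyl (2Z)-2-[(1R)-1-acetoxy-4-methylpent-3-en-1-yl]-3-iodoprop-2-enoate F2 and leave ethyl (2Z)-2-[(1S)-1-hydroxy-4-methylpent-3-en-1-yl]-3-iodoprop-2-enoate F3, which is removed by chromatography. Excess DIBAL-H then cleaves the acetate and reduces the ethyl ester of F2 in one operation, and the route is rejoined at diol 7.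

2. Step 14. The alkenylalane may be protonated before it couples, the transfer from aluminium to nickel may be slow so that methyl transfer from residual Me3Al competes, and long exposure to the Lewis-acidic medium may erode the allylic silyl ethers. The fallback separates the two bond formations and reverses the polarity of the coupling. It sets out from 16: the methylalumination is run briefly (water-accelerated variant, −23 °C) and quenched with iodine to give (1E,5E,9E,11R)-11-(tert-butyldimethylsilyloxy)-10-[(tert-butyldimethylsilyloxy)methyl]-1-iodo-2,6,14-trimethylpentadeca-1,5,9,13-tetraene F4. Chloride 21 is converted with zinc dust and LiCl in THF into (2,5-dimethoxy-3-methylbenzyl)zinc chloride F5. Palladium-catalysed Negishi coupling of F4 with F5 (Pd(PPh3)4, THF, rt) forms the same C1'–C2' bond with retention and returns to the route at 24.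

3. Step 16. Ce(IV) may attack the electron-rich trisubstituted alkenes or the allylic diol, or cause oxidative dimerisation, in competition with the oxidative demethylation. The fallback oxidises the ring before the chain is attached. It sets out from 21 and 16: CAN in MeCN/H2O converts 21 into 2-(chloromethyl)-6-methylcyclohexa-2,5-diene-1,4-dione F6. Alkenylalane 23, generated from 16 as in step 14 and freed of excess Me3Al, is coupled with F6 under Ni(0) catalysis, a coupling known for chloromethyl quinones. This gives 2-[(2E,6E,10E,12R)-12-(tert-butyldimethylsilyloxy)-11-[(tert-butyldimethylsilyloxy)methyl]-3,7,15-trimethylhexadeca-2,6,10,14-tetraen-1-yl]-6-methylcyclohexa-2,5-diene-1,4-dione F7. HF·pyridine in THF/pyridine then removes both silyl groups under non-basic conditions, and the route is rejoined at 26.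

**Further compounds**

F1 | step 2 | racemic ethyl (2Z)-2-(1-hydroxy-4-methylpent-3-en-1-yl)-3-iodoprop-2-enoate | CCOC(=O)/C(=C\I)C(O)CC=C(C)C
F2 | step 2 | ethyl (2Z)-2-[(1R)-1-acetoxy-4-methylpent-3-en-1-yl]-3-iodoprop-2-enoate | CCOC(=O)/C(=C\I)[C@H](OC(C)=O)CC=C(C)C
F3 | step 2 | ethyl (2Z)-2-[(1S)-1-hydroxy-4-methylpent-3-en-1-yl]-3-iodoprop-2-enoate | CCOC(=O)/C(=C\I)[C@@H](O)CC=C(C)C
F4 | step 14 | (1E,5E,9E,11R)-11-(tert-butyldimethylsilyloxy)-10-[(tert-butyldimethylsilyloxy)methyl]-1-iodo-2,6,14-trimethylpentadeca-1,5,9,13-tetraene | CC(C)=CC[C@@H](O[Si](C)(C)C(C)(C)C)/C(=C/CC/C(C)=C/CC/C(C)=C/I)CO[Si](C)(C)C(C)(C)C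
F5 | step 14 | (2,5-dimethoxy-3-methylbenzyl)zinc chloride | COc1cc(C)c(OC)c(C[Zn]Cl)c1
F6 | step 16 | 2-(chloromethyl)-6-methylcyclohexa-2,5-diene-1,4-dione | ClCC1=CC(=O)C=C(C)C1=O
F7 | step 16 | 2-[(2E,6E,10E,12R)-12-(tert-butyldimethylsilyloxy)-11-[(tert-butyldimethylsilyloxy)methyl]-3,7,15-trimethylhexadeca-2,6,10,14-tetraen-1-yl]-6-methylcyclohexa-2,5-diene-1,4-dione | CC(C)=CC[C@@H](O[Si](C)(C)C(C)(C)C)/C(=C/CC/C(C)=C/CC/C(C)=C/CC1=CC(=O)C=C(C)C1=O)CO[Si](C)(C)C(C)(C)C
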